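The slowness of the north-east run sits in its tail: it loses 40.7% of its starting material by 0.41 min, but the next 43.6% of the charge takes until 5.4 min.

| setting | north-east | east | south-east | west |
|---|---|---|---|---|
| starting material | 0.100 M | 0.0600 M | 0.150 M | 0.0500 M |
| coupling partner | 0.110 M | 0.0700 M | 0.110 M | 0.220 M |
| time |  |  |  | 5.4 min |

| run | time / min | [starting material] / M |
|---|---|---|
| north-east run | 0.41 | 0.0593 |
| north-east run | 1.2 | 0.0375 |
| north-east run | 2.4 | 0.0278 |
| north-east run | 3.8 | 0.0237 |
| north-east run | 5.4 | 0.0157 |
| east run | 0.41 | 0.0341 |
| east run | 1.2 | 0.0192 |
| east run | 2.4 | 0.0152 |
| east run | 3.8 | 0.0113 |
| east run | 5.4 | 0.0087 |
| south-east run | 0.41 | 0.0933 |
| south-east run | 1.2 | 0.0657 |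
| south-east run | 2.4 | 0.0502 |
| south-east run | 3.8 | 0.0373 |
| south-east run | 5.4 | 0.0310 |

(each reading ± 0.001 M)

- Overall: starting material + coupling partner -> target.
- Constant volume, constant temperature.
- "The second partner" is coupling partner.
- An order is taken over about fifteen percent of the charge, up and down.

* the power of [coupling partner] that the first rate follows, about the charge of the north-east run; measure it at two percent of starting material made into target
* the power of [starting material] that the first rate follows, about the charge of the north-east run; measure it at two percent of starting material made into target (one fixed amount of target, the same in the runs compared)
* starting material in the west run at 5.4 min, as a share of the starting material charged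

By the first reading the share gone is 40.7% in the north-east run, 43.2% in the east run and 37.8% in the south-east run, although the charges differ. A step whose speed is proportional to what is present gives a share that does not depend on the charge, and these shares are close to that. In the south-east run the 0.110 M of coupling partner charged is less than the 0.119 M of starting material that has disappeared by 5.4 min, so some of that starting material went without coupling partner.

My reckoning is that starting material first becomes an intermediate by itself, and coupling partner meets the intermediate afterwards. At first the intermediate grows steadily, at a pace set by the starting-material charge. The rate of target then follows intermediate times coupling partner, so it starts from nil and climbs with time, and the target made climbs with the square of time. A fixed small amount of target is therefore reached after a time that goes as one over the square root of the product of the charges. Putting that time back into the rate, I find that the rate at that amount follows the square root itself, so each order should be 0.5.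

For the north-east run this square root is 0.105 M: the square root of the two charges multiplied is the ramp charge. It is 0.0648 M in the east run, 0.128 M in the south-east run and 0.105 M in the west run.

For the late share I have no derivation, just a reading. The share left at the last reading, divided by the starting-material charge over the ramp charge, is 0.165 in the north-east run, 0.157 in the east run and 0.177 in the south-east run. Their mean gives the west run 7.92% left.

The forecast gives 0.3 for coupling partner, 1.1 for starting material and 10% left in the west run, with the caution: “These orders are rough.”

The flask gives 0.50 for coupling partner, 0.65 for starting material and 9.28% left in the west run.

    starting material ⇌ intermediate + by-product (1.332 min⁻¹, 37.56 M⁻¹ min⁻¹)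
    intermediate + coupling partner → target (12.42 M⁻¹ min⁻¹)
    starting material → decomposed substrate (0.1890 min⁻¹)
    2 coupling partner → lost reagent (4.764 M⁻¹ min⁻¹)

The ramp charge comes from the charges and the rates from the flask, and about the north-east charge the order in coupling partner stands at 0.50 and that in starting material at 0.65, against my 0.5 for each. On the south-east run the ramp charge over that of the north-east run is 1.22, and the simulated first rates stand in the ratio 1.29. The west share left belongs to a later part of the run, where coupling partner pairs off into lost reagent: the west run with that step taken away keeps 0.722% of its starting material.

All runs were generated by integration from invented constants.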